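Numbering: C1 = prenyl bridgehead, C2–C3–C4 = enolised diketone bridge (aroyl on C3), C5 = geranyl bridgehead, C6H2–C7H(prenyl)–C8Me2 = saturated bridge, C9 = bridge ketone; ring A = C1–C2–C3–C4–C5–C9, ring B = C1–C8–C7–C6–C5–C9.
Enabling feature: the C6–C7–C8 bridge with its C7 prenyl group is a lavandulyl chain on C5, C8 becomes a tertiary centre once C1–C8 is cut, and C1 is the central carbon of the C2/C9 β-dicarbonyl part of ring A. The bond between the two quaternary carbons C1 and C8 is therefore the union of a tertiary cation with an enol carbon around six-membered ring B.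
Cuts, in order: the two catechol O–Si bonds, C1–C8 (ring B opens to a dearomatised aroylphloroglucinol), C5–C6 (lavandulyl), C1–CH2 (prenyl), C5–CH2 (geranyl), and last C3–C(=O)Ar.
Forward: ring A is the carbon ring of phloroglucinol. It is aroylated (aryllithium plus aldehyde, then oxidation), C-geranylated, C-prenylated and dearomatised at C5 with (R)-lavandulyl triflate; ring B then closes, and only desilylation follows.
Stereochemistry: C7 comes from (R)-lavandulol. C5 forms without control in the dearomatisation and is secured by separating the isomers. C1 is dictated by C5 through the geometry of the bicycle.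

Key step: step 10

Assumption: (R)-lavandulol is bought enantiopure (it is also accessible from the racemate by lipase-catalysed acylation), and each enolised polyketone is drawn and named as one tautomer of a rapidly equilibrating set.

Step 1
Reactants: 1 3,4-dihydroxybenzaldehyde
Product: 2 3,4-bis(triisopropylsilyloxy)benzaldehyde
Conditions: TIPSCl (2.4 equiv), imidazole, DMF, rt
Reagents that add atoms: chlorotriisopropylsilane, CC(C)[Si](Cl)(C(C)C)C(C)C
Why: Standard imidazole-promoted O-silylation of phenols; the triisopropylsilyl ether is preferred to a smaller silyl ether because it must outlast methanolic HCl (step 5), an amidine base (steps 6 and 7) and a lithium amide (step 9) and still fall to fluoride.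

Step 2
Reactants: 3 phloroglucinol
Product: 4 1,3,5-tris(methoxymethoxy)benzene
Conditions: NaH, MOMCl, DMF, 0 °C to rt
Reagents that add atoms: chloromethyl methyl ether, COCCl
Why: Williamson etherification: the hard electrophile MOMCl alkylates the sodium phenoxide on oxygen, and the three acetal ethers later direct the lithiation.

Step 3
Reactants: 4 1,3,5-tris(methoxymethoxy)benzene, 2 3,4-bis(triisopropylsilyloxy)benzaldehyde
Product: 6 [3,4-bis(triisopropylsilyloxy)phenyl][2,4,6-tris(methoxymethoxy)phenyl]methanol (racemic), via 2,4,6-tris(methoxymethoxy)phenyllithium 5 (not isolated)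
Conditions: n-BuLi, THF, 0 °C; then 2, −78 °C; H2O
Reagents that add atoms: none
Why: Directed ortho-metalation between two MOM ethers and 1,2-addition of the aryllithium to the aldehyde join ring A to the aroyl carbon without the Lewis acid of a Friedel–Crafts acylation, which aryl silyl ethers would not survive; the carbinol centre forms racemic and is erased in step 4.

Step 4
Reactants: 6 [3,4-bis(triisopropylsilyloxy)phenyl][2,4,6-tris(methoxymethoxy)phenyl]methanol
Product: 7 [3,4-bis(triisopropylsilyloxy)phenyl][2,4,6-tris(methoxymethoxy)phenyl]methanone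
Conditions: IBX, DMSO–THF, rt
Reagents that add atoms: none
Why: IBX oxidation of a doubly benzylic secondary alcohol is fast under neutral conditions that leave acetal and silyl ethers alone.

Step 5
Reactants: 7 [3,4-bis(triisopropylsilyloxy)phenyl][2,4,6-tris(methoxymethoxy)phenyl]methanone
Product: 8 [3,4-bis(triisopropylsilyloxy)phenyl](2,4,6-trihydroxyphenyl)methanone
Conditions: conc. HCl (cat.), MeOH–THF, 40 °C
Reagents that add atoms: none
Why: Acid-catalysed transacetalisation to methanol removes aryl MOM ethers (the two next to the ketone first), while aryl triisopropylsilyl ethers are cleaved far more slowly by dilute acid and no alkene is yet present.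

Step 6
Reactants: 8 [3,4-bis(triisopropylsilyloxy)phenyl](2,4,6-trihydroxyphenyl)methanone, 9 geranyl bromide
Product: 10 [3,4-bis(triisopropylsilyloxy)phenyl]{3-[(2E)-3,7-dimethylocta-2,6-dienyl]-2,4,6-trihydroxyphenyl}methanone
Conditions: DBU, 9 (0.9 equiv), THF, 0 °C to rt
Reagents that add atoms: none
Why: C-allylation of an acylphloroglucinol anion with an allylic bromide and DBU in THF is a known phenoxide C-alkylation; a slight deficit of 9 holds back a second allylation and the anhydrous amidine base spares the silyl ethers.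

Step 7
Reactants: 10 the 3-geranyl aroylphloroglucinol, 11 prenyl bromide
Product: 12 [3,4-bis(triisopropylsilyloxy)phenyl]{3-[(2E)-3,7-dimethylocta-2,6-dienyl]-2,4,6-trihydroxy-5-(3-methylbut-2-enyl)phenyl}methanone
Conditions: DBU, 11 (1.0 equiv), THF, 0 °C to rt
Reagents that add atoms: none
Why: Same phenoxide C-allylation: the last ring CH is the most accessible nucleophilic carbon and attack there restores the aromatic ring, so it is preferred to ipso attack at the geranyl-bearing carbon.

Step 8
Reactants: 13 (R)-lavandulol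
Product: 14 (2R)-5-methyl-2-(prop-1-en-2-yl)hex-4-enyl trifluoromethanesulfonate
Conditions: Tf2O, 2,6-lutidine, CH2Cl2, −78 °C; cold aqueous wash, used at once
Reagents that add atoms: trifluoromethanesulfonic anhydride, O=S(=O)(OS(=O)(=O)C(F)(F)F)C(F)(F)F
Why: Sulfonylation of a primary alcohol with Tf2O and a hindered pyridine touches no bond at the stereocentre, so the (R) configuration (the later C7) is kept, and the triflate supplies the reactivity that a β-branched primary carbon needs.

Step 9
Reactants: 12 the 3-geranyl-5-prenyl aroylphloroglucinol, 14 (R)-lavandulyl triflate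
Product: 15 (6S)-2-[3,4-bis(triisopropylsilyloxy)benzoyl]-6-[(2E)-3,7-dimethylocta-2,6-dienyl]-3,5-dihydroxy-4-(3-methylbut-2-enyl)-6-[(2S)-5-methyl-2-(prop-1-en-2-yl)hex-4-enyl]cyclohexa-2,4-dien-1-one
Conditions: LiHMDS (3.0 equiv), THF, −78 to 0 °C; 14, −78 to 0 °C; 1 M HCl; preparative HPLC
Reagents that add atoms: none
Why: Alkylative dearomatisation of the lithium salt of a fully substituted acylphloroglucinol by a β-branched primary triflate is a known reaction type that alkylates an alkyl-bearing ring carbon; neither the choice between the geranyl- and the prenyl-bearing carbon nor the face is controlled (C7 is too remote), so C5 is secured by isolating the (6S) isomer with the quaternary carbon at the geranyl position from the four C-alkylated isomers, C7 being untouched (its descriptor changes to S only through ligand priorities).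

Step 10
Reactants: 15 the C5-geranyl C5-lavandulyl C1-prenyl dearomatised aroylphloroglucinol
Product: 17 (1R,5R,7S)-3-[3,4-bis(triisopropylsilyloxy)benzoyl]-5-[(2E)-3,7-dimethylocta-2,6-dienyl]-4-hydroxy-8,8-dimethyl-1,7-bis(3-methylbut-2-enyl)bicyclo[3.3.1]non-3-ene-2,9-dione, via bis(trimethylsilyl) dienol ether 16 (not isolated)
Conditions: MSTFA, CH2Cl2, rt, then evaporation; [N,N′-bis(3,5-di-tert-butylsalicylidene)-1,2-cyclohexanediaminato]cobalt, Co(C36H52N2O2) (5 mol %), N-fluoro-2,4,6-trimethylpyridinium triflate (1.05 equiv), PhSiH3 (1.1 equiv), PhCF3, 4 Å sieves, 0 °C to rt; pH 5 buffer–THF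
Reagents that add atoms: none
Why: Proposed new method: the cobalt hydride formed from the divalent cobalt complex, the N–F oxidant and PhSiH3 delivers a hydrogen atom to the CH2 end of the isopropenyl group of 16, the tertiary C8 radical is trapped by cobalt and oxidised to a tetravalent alkylcobalt that acts as the C8 cation, the C1=C9 silyl enol ether attacks it through C1, and the C9 silyloxycarbenium ion sheds its silyl group to leave the C9 ketone. The closest known reaction types are cobalt-hydride radical–polar crossover hydrofunctionalisation (shown with O, N and arene nucleophiles and in polyene cyclisation), the Reetz tert-alkylation of silyl enol ethers, which joins two quaternary carbons, and the acid-induced cation closure of dearomatised acylphloroglucinol enol ethers to the same bicycle; new is the pairing of the first way of making the cation with an enol-carbon terminator on this ring system. Ring B (C1–C8–C7–C6–C5–C9) closes as a six-membered ring in a 6-(enolendo) mode onto a trigonal cationic carbon, through a chair in which C6 stands axial on C5 of ring A and the C7 prenyl group lies equatorial. C1 is the only new stereocentre and is fixed by C5, because the three-atom tether can reach C1 only on the ring-A face that carries C6, and the (6S,2S) pairing of 15 is the one that lets the C7 prenyl group stay equatorial in that chair. Hydrogen transfer must go to the isopropenyl group alone, which is secured by its 1,1-disubstitution (the four trisubstituted side-chain alkenes and the two fully substituted ring alkenes accept hydrogen atoms from the bulky hydride far more slowly) and by the oxidant being the limiting reagent. Capture must occur at C1 and not at oxygen or C3: free enol OH groups would be expected to close a six-membered ether as alcohols and phenols do under these conditions, so both are silylated beforehand, silyl enol ethers meet tertiary cations at carbon, and C3 is deactivated and crowded by the aroyl group.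

Step 11
Reactants: 17 the bis(triisopropylsilyl) ether of the target
Product: 18 (1R,5R,7S)-3-(3,4-dihydroxybenzoyl)-5-[(2E)-3,7-dimethylocta-2,6-dienyl]-4-hydroxy-8,8-dimethyl-1,7-bis(3-methylbut-2-enyl)bicyclo[3.3.1]non-3-ene-2,9-dione (target)
Conditions: TBAF (2.2 equiv), AcOH (2.2 equiv), THF, 0 °C, argon
Reagents that add atoms: none
Why: Fluoride-induced cleavage of aryl silyl ethers is fast at 0 °C, and the acetic acid buffer keeps catecholate and enolate concentrations low, so that neither air oxidation of the catechol nor base- or acid-induced closure of the enol onto a prenyl group should intervene; no stereocentre is touched.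

Compound list
1 | 3,4-dihydroxybenzaldehyde | O=Cc1ccc(O)c(O)c1 | starting material
2 | 3,4-bis(triisopropylsilyloxy)benzaldehyde | O=Cc1ccc(O[Si](C(C)C)(C(C)C)C(C)C)c(O[Si](C(C)C)(C(C)C)C(C)C)c1 | intermediate
3 | phloroglucinol | Oc1cc(O)cc(O)c1 | starting material
4 | 1,3,5-tris(methoxymethoxy)benzene | COCOc1cc(OCOC)cc(OCOC)c1 | intermediate
5 | 2,4,6-tris(methoxymethoxy)phenyllithium | [Li]c1c(OCOC)cc(OCOC)cc1OCOC | intermediate
6 | [3,4-bis(triisopropylsilyloxy)phenyl][2,4,6-tris(methoxymethoxy)phenyl]methanol (racemic) | OC(c1ccc(O[Si](C(C)C)(C(C)C)C(C)C)c(O[Si](C(C)C)(C(C)C)C(C)C)c1)c1c(OCOC)cc(OCOC)cc1OCOC | intermediate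
7 | [3,4-bis(triisopropylsilyloxy)phenyl][2,4,6-tris(methoxymethoxy)phenyl]methanone | O=C(c1ccc(O[Si](C(C)C)(C(C)C)C(C)C)c(O[Si](C(C)C)(C(C)C)C(C)C)c1)c1c(OCOC)cc(OCOC)cc1OCOC | intermediate
8 | [3,4-bis(triisopropylsilyloxy)phenyl](2,4,6-trihydroxyphenyl)methanone | O=C(c1ccc(O[Si](C(C)C)(C(C)C)C(C)C)c(O[Si](C(C)C)(C(C)C)C(C)C)c1)c1c(O)cc(O)cc1O | intermediate
9 | geranyl bromide | CC(C)=CCC/C(C)=C/CBr | starting material
10 | 3-geranyl derivative of 8 | CC(C)=CCC/C(C)=C/Cc1c(O)cc(O)c(C(=O)c2ccc(O[Si](C(C)C)(C(C)C)C(C)C)c(O[Si](C(C)C)(C(C)C)C(C)C)c2)c1O | intermediate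
11 | prenyl bromide | CC(C)=CCBr | starting material
12 | 3-geranyl-5-prenyl derivative of 8 | CC(C)=CCC/C(C)=C/Cc1c(O)c(CC=C(C)C)c(O)c(C(=O)c2ccc(O[Si](C(C)C)(C(C)C)C(C)C)c(O[Si](C(C)C)(C(C)C)C(C)C)c2)c1O | intermediate
13 | (R)-lavandulol | OC[C@H](CC=C(C)C)C(C)=C | starting material
14 | (R)-lavandulyl triflate | O=S(=O)(OC[C@H](CC=C(C)C)C(C)=C)C(F)(F)F | intermediate
15 | (6S,2S) dearomatised precursor (C5 geranyl and lavandulyl, C1 prenyl, C3 aroyl) | CC(C)=CCC/C(C)=C/C[C@@]1(C[C@H](CC=C(C)C)C(C)=C)C(=O)C(C(=O)c2ccc(O[Si](C(C)C)(C(C)C)C(C)C)c(O[Si](C(C)C)(C(C)C)C(C)C)c2)=C(O)C(CC=C(C)C)=C1O | intermediate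
16 | 3,5-bis(trimethylsilyl) dienol ether of 15 | CC(C)=CCC/C(C)=C/C[C@@]1(C[C@H](CC=C(C)C)C(C)=C)C(=O)C(C(=O)c2ccc(O[Si](C(C)C)(C(C)C)C(C)C)c(O[Si](C(C)C)(C(C)C)C(C)C)c2)=C(O[Si](C)(C)C)C(CC=C(C)C)=C1O[Si](C)(C)C | intermediate
17 | (1R,5R,7S) bis(triisopropylsilyl) ether of the target | CC(C)=CCC/C(C)=C/C[C@@]12C[C@H](CC=C(C)C)C(C)(C)[C@@](CC=C(C)C)(C(=O)C(C(=O)c3ccc(O[Si](C(C)C)(C(C)C)C(C)C)c(O[Si](C(C)C)(C(C)C)C(C)C)c3)=C1O)C2=O | intermediate
18 | CNP0160101.4, (1R,5R,7S) | CC(C)=CCC/C(C)=C/C[C@@]12C[C@H](CC=C(C)C)C(C)(C)[C@@](CC=C(C)C)(C(=O)C(C(=O)c3ccc(O)c(O)c3)=C1O)C2=O | target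

Total step count: 11. Longest linear sequence: 9 steps (2, 3, 4, 5, 6, 7, 9, 10, 11; the branch through step 1 is equally long).

Steps most likely to fail

Step 10.
- Possible failures: hydrogen-atom transfer to a trisubstituted side-chain alkene; stripping or fluorination of the dienol ether by fluoride or the N–F salt; proton loss from the C8 cation (alkene isomerisation); closure through a carbonyl oxygen or through the inner geranyl alkene.
- The fallback uses known chemistry. It separates hydrogen transfer from C–C bond formation, so no oxidant is present when nucleophile and cation meet. It sets out from 15 and returns at 17.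
- Cobalt-catalysed hydrogen-atom-transfer hydrochlorination (Co(BF4)2·6H2O, potassium N-(3,5-di-tert-butylsalicylidene)-2,2-diphenylglycinate, PhSiH3, TsCl, EtOH, rt) adds H and Cl to the isopropenyl group and gives the tertiary chloride F1.
- MSTFA turns F1 into its bis(trimethylsilyl) dienol ether F2.
- TiCl4 in CH2Cl2 at −45 °C ionises the C8–Cl bond, and the silyl enol ether closes at C1 (Reetz tert-alkylation). Aqueous work-up gives 17.

Step 9.
- Possible failures: attack at the prenyl-bearing instead of the geranyl-bearing carbon, on either face or at oxygen; elimination or solvolysis of the triflate; incomplete separation of four closely related isomers.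
- The fallback blocks the competing carbon. It sets out from 8 and returns at 15.
- NBS (1 equiv, CH2Cl2, −78 °C) brominates one of the two equivalent ring CH positions and gives the bromo aroylphloroglucinol F3.
- DBU and 9 allylate the last CH to the bromo geranyl compound F4.
- LiHMDS and 14 can then alkylate only the geranyl-bearing carbon. Separating just two C5 epimers leaves the bromodienone F5.
- Aqueous Na2SO3 in THF reduces the 2-bromo-1,3-dicarbonyl unit to the C1–H dienone F6.
- DBU and 11 prenylate C1, the only free nucleophilic carbon, to 15.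

Step 6 (and likewise step 7).
- Possible failures: double allylation, O-allylation, and migration or loss of a silyl group in the presence of phenoxides.
- The fallback forms both ring–allyl bonds from aryllithiums before the phenols are freed. It sets out from 4 and returns at 12.
- Lithiation as in step 3 (5) and quench with 9 give 2-geranyl-1,3,5-tris(methoxymethoxy)benzene F7.
- A second n-BuLi treatment gives the aryllithium F8, which 11 converts into the geranyl prenyl arene F9.
- A third lithiation gives the aryllithium F10, which adds to aldehyde 2 to give the carbinol F11.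
- IBX gives the ketone F12.
- Brief treatment with catalytic HCl in MeOH at rt, as used for MOM ethers of prenylated phenols, frees 12.

Further compounds
F1 | step 10 | tertiary chloride: 15 with 2-chloropropan-2-yl in place of isopropenyl (same configuration) | CC(C)=CCC/C(C)=C/C[C@@]1(C[C@H](CC=C(C)C)C(C)(C)Cl)C(=O)C(C(=O)c2ccc(O[Si](C(C)C)(C(C)C)C(C)C)c(O[Si](C(C)C)(C(C)C)C(C)C)c2)=C(O)C(CC=C(C)C)=C1O
F2 | step 10 | 3,5-bis(trimethylsilyl) dienol ether of F1 | CC(C)=CCC/C(C)=C/C[C@@]1(C[C@H](CC=C(C)C)C(C)(C)Cl)C(=O)C(C(=O)c2ccc(O[Si](C(C)C)(C(C)C)C(C)C)c(O[Si](C(C)C)(C(C)C)C(C)C)c2)=C(O[Si](C)(C)C)C(CC=C(C)C)=C1O[Si](C)(C)C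
F3 | step 9 | [3,4-bis(triisopropylsilyloxy)phenyl](3-bromo-2,4,6-trihydroxyphenyl)methanone | O=C(c1ccc(O[Si](C(C)C)(C(C)C)C(C)C)c(O[Si](C(C)C)(C(C)C)C(C)C)c1)c1c(O)cc(O)c(Br)c1O
F4 | step 9 | 3-bromo-5-geranyl derivative of 8 | CC(C)=CCC/C(C)=C/Cc1c(O)c(Br)c(O)c(C(=O)c2ccc(O[Si](C(C)C)(C(C)C)C(C)C)c(O[Si](C(C)C)(C(C)C)C(C)C)c2)c1O
F5 | step 9 | bromodienone: 15 with Br in place of the C1 prenyl group (same configuration) | CC(C)=CCC/C(C)=C/C[C@@]1(C[C@H](CC=C(C)C)C(C)=C)C(=O)C(C(=O)c2ccc(O[Si](C(C)C)(C(C)C)C(C)C)c(O[Si](C(C)C)(C(C)C)C(C)C)c2)=C(O)C(Br)=C1O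
F6 | step 9 | C1–H dienone: 15 with H in place of the C1 prenyl group (same configuration) | CC(C)=CCC/C(C)=C/C[C@@]1(C[C@H](CC=C(C)C)C(C)=C)C(=O)C(C(=O)c2ccc(O[Si](C(C)C)(C(C)C)C(C)C)c(O[Si](C(C)C)(C(C)C)C(C)C)c2)=C(O)C=C1O
F7 | step 6 | 2-geranyl-1,3,5-tris(methoxymethoxy)benzene | CC(C)=CCC/C(C)=C/Cc1c(OCOC)cc(OCOC)cc1OCOC
F8 | step 6 | 3-geranyl-2,4,6-tris(methoxymethoxy)phenyllithium | CC(C)=CCC/C(C)=C/Cc1c(OCOC)cc(OCOC)c([Li])c1OCOC
F9 | step 6 | 2-geranyl-4-prenyl-1,3,5-tris(methoxymethoxy)benzene | CC(C)=CCC/C(C)=C/Cc1c(OCOC)cc(OCOC)c(CC=C(C)C)c1OCOC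
F10 | step 6 | 3-geranyl-5-prenyl-2,4,6-tris(methoxymethoxy)phenyllithium | CC(C)=CCC/C(C)=C/Cc1c(OCOC)c([Li])c(OCOC)c(CC=C(C)C)c1OCOC
F11 | step 6 | [3,4-bis(triisopropylsilyloxy)phenyl][3-geranyl-5-prenyl-2,4,6-tris(methoxymethoxy)phenyl]methanol (racemic) | CC(C)=CCC/C(C)=C/Cc1c(OCOC)c(C(O)c2ccc(O[Si](C(C)C)(C(C)C)C(C)C)c(O[Si](C(C)C)(C(C)C)C(C)C)c2)c(OCOC)c(CC=C(C)C)c1OCOC
F12 | step 6 | [3,4-bis(triisopropylsilyloxy)phenyl][3-geranyl-5-prenyl-2,4,6-tris(methoxymethoxy)phenyl]methanone | CC(C)=CCC/C(C)=C/Cc1c(OCOC)c(C(=O)c2ccc(O[Si](C(C)C)(C(C)C)C(C)C)c(O[Si](C(C)C)(C(C)C)C(C)C)c2)c(OCOC)c(CC=C(C)C)c1OCOC
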